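The route rests on a one-carbon ring expansion. The seven-membered ring (C1, C5, C6, C7, C8, C9, C10; daucane numbering) is grown from the six-membered ring of a trans-hydrindanone by inserting C9 between the C10 carbonyl and C8. Because C1 is quaternary, the C10 ketone can enolise only towards the methyl-bearing C8. Cyclopropanation of that silyl enol ether, then Fe(III)-mediated opening of the siloxycyclopropane (Ito–Saegusa), delivers in one operation the cycloheptenone with the C10 oxygen, the C8=C9 double bond and the C8 methyl in place. The precursor, a 1,7-dihydroxy-3a,5-dimethyl-1-isopropylhydrindan-4-one, comes from an enantioselective NHC benzoin desymmetrisation, isopropyl addition and hydroboration.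

Key step: step 11

Remarks and assumptions
- Daucane numbering is used in the explanations: C1 (quaternary, CH3), C2, C3, C4 (C–OH, isopropyl), C5 (ring-fusion CH), C6 (CH–O), C7 (CH2), C8 (C–CH3), C9, C10 (CH–O). α is the face of the C1 methyl, β the opposite face. The target has 4α-OH, 4β-isopropyl, 5β-H, 6β-O and 10β-O. In the names, daucane C1/C4/C5/C6/C8/C10 are indene C3a/C1/C7a/C7/C5/C4 and azulene C8a/C3/C3a/C4/C6/C8.
- Assumption: in step 2 the enantiomer of the aminoindanol-derived triazolium precatalyst that gives (3aS,7aR)-4 is used. Both enantiomers are accessible from the two cis-1-amino-2-indanols, and the sense of induction is to be confirmed on 4.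
- The facial outcome of the step 13 reduction is not secure; the fallback for step 14 covers the opposite outcome.

Step 1
Reactants: 1 2-methylcyclohexane-1,3-dione; 2 acrolein
Product: 3 3-(1-methyl-2,6-dioxocyclohexyl)propanal
Conditions: H2O, rt
Reagents that add atoms: none
Why: Michael addition of the enolised 1,3-dione to acrolein gives the C2-alkylated, still achiral trione with the two ring carbonyls enantiotopic.

Step 2
Reactants: 3 3-(1-methyl-2,6-dioxocyclohexyl)propanal
Product: 4 (3aS,7aR)-7a-hydroxy-3a-methylhexahydro-1H-indene-1,4(2H)-dione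
Conditions: chiral aminoindanol-derived N-C6F5 triazolium tetrafluoroborate (10 mol %), Et3N (10 mol %), toluene, rt
Reagents that add atoms: none
Why: NHC-catalysed intramolecular crossed benzoin reaction in which the Breslow intermediate adds 5-exo to one of the two enantiotopic ring carbonyls; the chiral carbene selects the carbonyl and so sets the quaternary C1 and the cis carbinol C5 (the three-atom tether enforces cis fusion).

Step 3
Reactants: 4 (3aS,7aR)-7a-hydroxy-3a-methylhexahydro-1H-indene-1,4(2H)-dione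
Product: 5 (3aS)-3a-methyl-3,3a,5,6-tetrahydro-1H-indene-1,4(2H)-dione
Conditions: Burgess reagent, THF, 50 °C
Reagents that add atoms: none
Why: Burgess dehydration (syn elimination) of the tertiary alcohol can only run towards C6, because its other neighbours are a carbonyl carbon and the quaternary C1, and gives the C4(=O)–C5=C6 enone without touching C1.

Step 4
Reactants: 5 (3aS)-3a-methyl-3,3a,5,6-tetrahydro-1H-indene-1,4(2H)-dione
Product: 6 (3a'S)-3a'-methyl-3',3a',5',6'-tetrahydrospiro[[1,3]dioxolane-2,4'-inden]-1'(2'H)-one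
Conditions: ethylene glycol, TsOH (cat.), benzene, reflux (Dean–Stark)
Reagents that add atoms: ethylene glycol, OCCO
Why: chemoselective acetalisation of the saturated C10 ketone in the presence of the much less electrophilic conjugated C4 carbonyl, as in the selective ketalisation of the Wieland–Miescher ketone.

Step 5
Reactants: 6 (3a'S)-3a'-methyl-3',3a',5',6'-tetrahydrospiro[[1,3]dioxolane-2,4'-inden]-1'(2'H)-one
Product: 7 (1'R,3a'S)-3a'-methyl-1'-(propan-2-yl)-1',2',3',3a',5',6'-hexahydrospiro[[1,3]dioxolane-2,4'-inden]-1'-ol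
Conditions: i-PrMgCl, CeCl3, THF, −78 to 0 °C
Reagents that add atoms: isopropylmagnesium chloride, CC(C)[Mg]Cl
Why: organocerium (Imamoto) 1,2-addition to the enone suppresses enolisation, reduction and 1,4-addition; attack on C4 anti to the pseudo-axial angular methyl (1,3-related) places isopropyl β and hydroxyl α.

Step 6
Reactants: 7 (1'R,3a'S)-3a'-methyl-1'-(propan-2-yl)-1',2',3',3a',5',6'-hexahydrospiro[[1,3]dioxolane-2,4'-inden]-1'-ol
Product: 9 (1'R,3a'S,7'S,7a'S)-3a'-methyl-1'-(propan-2-yl)octahydrospiro[[1,3]dioxolane-2,4'-indene]-1',7'-diol, via alkylborane 8 (not isolated)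
Conditions: BH3·THF, THF, 0 °C to rt; then NaOH, H2O2
Reagents that add atoms: hydrogen peroxide, OO
Why: hydroboration–oxidation (syn, anti-Markovnikov; boron to C6, hydrogen to C5) from the β-face, opposite the axial angular methyl and the pseudo-axial C4–O bond, sets 5β-H (trans ring fusion) and 6β-OH in one step, with retention in the oxidation.

Step 7
Reactants: 9 (1'R,3a'S,7'S,7a'S)-3a'-methyl-1'-(propan-2-yl)octahydrospiro[[1,3]dioxolane-2,4'-indene]-1',7'-diol
Product: 10 (1R,3aS,7S,7aS)-1,7-dihydroxy-3a-methyl-1-(propan-2-yl)octahydro-4H-inden-4-one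
Conditions: 1 M HCl, THF, rt
Reagents that add atoms: none
Why: acid hydrolysis of the dioxolane frees the C10 ketone; the saturated alcohols survive and no stereocentre is α to the carbonyl, so nothing can epimerise.

Step 8
Reactants: 10 (1R,3aS,7S,7aS)-1,7-dihydroxy-3a-methyl-1-(propan-2-yl)octahydro-4H-inden-4-one
Product: 12 (1R,3aS,7S,7aS)-1,7-dihydroxy-3a,5-dimethyl-1-(propan-2-yl)octahydro-4H-inden-4-one (both C5 epimers), via lithium enolate 11 (not isolated)
Conditions: LDA (3.2 equiv), THF, −78 to −40 °C; then MeI (1.1 equiv), −78 °C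
Reagents that add atoms: iodomethane, CI
Why: enolate C-alkylation; only C8 carries α-hydrogens because C1 is quaternary, the lithium alkoxides are poor nucleophiles towards MeI at −78 °C, and the new C8 centre is inconsequential since it later becomes sp2.

Step 9
Reactants: 12 (1R,3aS,7S,7aS)-1,7-dihydroxy-3a,5-dimethyl-1-(propan-2-yl)octahydro-4H-inden-4-one
Product: 13 (1R,3aS,7S,7aS)-3a,5-dimethyl-1-(propan-2-yl)-1,4,7-tris[(trimethylsilyl)oxy]-2,3,3a,6,7,7a-hexahydro-1H-indene
Conditions: TMSOTf, Et3N, CH2Cl2, 0 °C to rt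
Reagents that add atoms: trimethylsilyl trifluoromethanesulfonate, C[Si](C)(C)OS(=O)(=O)C(F)(F)F
Why: soft enolisation and silylation give the only possible enol ether (C10=C8, tetrasubstituted) and cap both hydroxyls as TMS ethers in the same operation.

Step 10
Reactants: 13 (1R,3aS,7S,7aS)-3a,5-dimethyl-1-(propan-2-yl)-1,4,7-tris[(trimethylsilyl)oxy]-2,3,3a,6,7,7a-hexahydro-1H-indene
Product: 14 (1R,3aS,7S,7aS)-3a,5-dimethyl-4,5-methano-1-(propan-2-yl)-1,4,7-tris[(trimethylsilyl)oxy]octahydro-1H-indene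
Conditions: Et2Zn, CH2I2, CH2Cl2, 0 °C to rt
Reagents that add atoms: diiodomethane, ICI
Why: Furukawa–Simmons–Smith cyclopropanation of the electron-rich silyl enol ether puts the future C9 as a CH2 bridge across C10–C8; the face of addition is irrelevant because both cyclopropane carbons end sp2.

Step 11
Reactants: 14 (1R,3aS,7S,7aS)-3a,5-dimethyl-4,5-methano-1-(propan-2-yl)-1,4,7-tris[(trimethylsilyl)oxy]octahydro-1H-indene
Product: 16 (3R,3aS,4S,8aS)-3,4-dihydroxy-6,8a-dimethyl-3-(propan-2-yl)-2,3,3a,4,5,8a-hexahydroazulen-8(1H)-one, via β-chloro ketone 15 (not isolated)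
Conditions: FeCl3, DMF, 0 °C to rt; then NaOAc, MeOH, 65 °C; 1 M HCl work-up
Reagents that add atoms: none
Why: Fe(III) exchanges the cyclopropanol silyl group and oxidises the iron alkoxide to the cyclopropyloxy radical, whose β-scission breaks the C10–C8 bond shared by the three- and six-membered rings to give the C10 ketone and a tertiary C8 radical in a seven-membered ring; chlorine transfer from FeCl3 gives β-chloro ketone 15, and acetate removes HCl by E1cB through the only α-CH2 (C9). The closest known reaction is the Ito–Saegusa oxidative ring expansion of 1-siloxybicyclo[n.1.0]alkanes (2-methylcyclohexanone to 3-methylcyclohept-2-enone). No ring is closed: the seven-membered ring arises by fragmentation of the zero-atom bridge of the bicyclo[4.1.0]heptane, that is, ring expansion by the carbenoid carbon C9. No stereocentre is created (C8, C9 and C10 end sp2), and C1, C4, C5 and C6 are not touched. The step needs cleavage of the internal rather than the external cyclopropane bond, which strain relief and the tertiary character of the C8 radical secure, and conjugated elimination, which the acidity of the C9 hydrogens next to the quaternary C1 secures.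

Step 12
Reactants: 16 (3R,3aS,4S,8aS)-3,4-dihydroxy-6,8a-dimethyl-3-(propan-2-yl)-2,3,3a,4,5,8a-hexahydroazulen-8(1H)-one; 17 angelic acid
Product: 19 (3R,3aS,4S,8aS)-3-hydroxy-6,8a-dimethyl-8-oxo-3-(propan-2-yl)-1,2,3,3a,4,5,8,8a-octahydroazulen-4-yl (2Z)-2-methylbut-2-enoate, via mixed anhydride 18 (not isolated)
Conditions: 2,4,6-trichlorobenzoyl chloride, Et3N, toluene, rt; then 16, 75 °C (no DMAP)
Reagents that add atoms: none
Why: Yamaguchi esterification through the mixed anhydride without DMAP is the standard way to keep the Z geometry of an angelate; only the secondary C6 hydroxyl reacts (the tertiary C4 hydroxyl is inert), with retention at C6.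

Step 13
Reactants: 19 (3R,3aS,4S,8aS)-3-hydroxy-6,8a-dimethyl-8-oxo-3-(propan-2-yl)-1,2,3,3a,4,5,8,8a-octahydroazulen-4-yl (2Z)-2-methylbut-2-enoate
Product: 20 (3R,3aS,4S,8S,8aS)-3,8-dihydroxy-6,8a-dimethyl-3-(propan-2-yl)-1,2,3,3a,4,5,8,8a-octahydroazulen-4-yl (2Z)-2-methylbut-2-enoate
Conditions: NaBH4, CeCl3·7H2O, MeOH, −78 to −40 °C
Reagents that add atoms: none
Why: Luche 1,2-reduction of the enone; hydride should add to C10 from the β-face, anti to the pseudo-axial angular methyl on the neighbouring quaternary C1, giving the 10α-alcohol (8S), while the conjugated ester is untouched.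

Step 14
Reactants: 20 (3R,3aS,4S,8S,8aS)-3,8-dihydroxy-6,8a-dimethyl-3-(propan-2-yl)-1,2,3,3a,4,5,8,8a-octahydroazulen-4-yl (2Z)-2-methylbut-2-enoate; 17 angelic acid
Product: 21 (3R,3aS,4S,8R,8aS)-3-hydroxy-6,8a-dimethyl-3-(propan-2-yl)-1,2,3,3a,4,5,8,8a-octahydroazulene-4,8-diyl bis[(2Z)-2-methylbut-2-enoate] (CNP0183261.1)
Conditions: PPh3, DIAD, toluene, 0 °C to rt
Reagents that add atoms: none
Why: Mitsunobu esterification with SN2 inversion at the allylic carbinol; the carboxylate enters from the β-face (anti to the angular methyl, the face the hydride used) to set the 10β-ester (8R), the acid is never activated as an acyl donor so its Z double bond is preserved, and the tertiary alcohol is inert.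

Compound list
1 | 2-methylcyclohexane-1,3-dione | CC1C(=O)CCCC1=O | starting material
2 | acrolein (prop-2-enal) | C=CC=O | starting material
3 | 3-(1-methyl-2,6-dioxocyclohexyl)propanal | CC1(CCC=O)C(=O)CCCC1=O | intermediate
4 | (3aS,7aR)-7a-hydroxy-3a-methylhexahydro-1H-indene-1,4(2H)-dione (cis-fused; OH cis to CH3) | C1CCC(=O)[C@@]2(C)CCC(=O)[C@@]12O | intermediate
5 | (3aS)-3a-methyl-3,3a,5,6-tetrahydro-1H-indene-1,4(2H)-dione (enone C1=O/C7a=C7; saturated ketone C4) | C1CCC(=O)[C@@]2(C)CCC(=O)C2=1 | intermediate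
6 | (3a'S)-3a'-methyl-3',3a',5',6'-tetrahydrospiro[[1,3]dioxolane-2,4'-inden]-1'(2'H)-one | C1CCC3(OCCO3)[C@@]2(C)CCC(=O)C2=1 | intermediate
7 | (1'R,3a'S)-3a'-methyl-1'-(propan-2-yl)-1',2',3',3a',5',6'-hexahydrospiro[[1,3]dioxolane-2,4'-inden]-1'-ol (OH cis to CH3) | C1CCC3(OCCO3)[C@@]2(C)CC[C@@](O)(C(C)C)C2=1 | intermediate
8 | alkylborane from 7 (BH2 on C7', O-borylated at C1'; not isolated) | B[C@H]1CCC3(OCCO3)[C@@]2(C)CC[C@@](OB)(C(C)C)[C@H]12 | intermediate
9 | (1'R,3a'S,7'S,7a'S)-3a'-methyl-1'-(propan-2-yl)octahydrospiro[[1,3]dioxolane-2,4'-indene]-1',7'-diol (trans-fused) | O[C@H]1CCC3(OCCO3)[C@@]2(C)CC[C@@](O)(C(C)C)[C@H]12 | intermediate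
10 | (1R,3aS,7S,7aS)-1,7-dihydroxy-3a-methyl-1-(propan-2-yl)octahydro-4H-inden-4-one | O[C@H]1CCC(=O)[C@@]2(C)CC[C@@](O)(C(C)C)[C@H]12 | intermediate
11 | trilithium enolate-dialkoxide of 10 (not isolated) | [Li]O[C@H]1CC=C(O[Li])[C@@]2(C)CC[C@@](O[Li])(C(C)C)[C@H]12 | intermediate
12 | (1R,3aS,7S,7aS)-1,7-dihydroxy-3a,5-dimethyl-1-(propan-2-yl)octahydro-4H-inden-4-one (C5 epimers) | O[C@H]1CC(C)C(=O)[C@@]2(C)CC[C@@](O)(C(C)C)[C@H]12 | intermediate
13 | (1R,3aS,7S,7aS)-3a,5-dimethyl-1-(propan-2-yl)-1,4,7-tris[(trimethylsilyl)oxy]-2,3,3a,6,7,7a-hexahydro-1H-indene | C[Si](C)(C)O[C@H]1CC(C)=C(O[Si](C)(C)C)[C@@]2(C)CC[C@@](O[Si](C)(C)C)(C(C)C)[C@H]12 | intermediate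
14 | (1R,3aS,7S,7aS)-3a,5-dimethyl-4,5-methano-1-(propan-2-yl)-1,4,7-tris[(trimethylsilyl)oxy]octahydro-1H-indene (siloxycyclopropane; cyclopropane face unassigned) | C[Si](C)(C)O[C@H]1CC4(C)CC4(O[Si](C)(C)C)[C@@]2(C)CC[C@@](O[Si](C)(C)C)(C(C)C)[C@H]12 | intermediate
15 | (3R,3aS,4S,8aS)-6-chloro-6,8a-dimethyl-3-(propan-2-yl)-3,4-bis[(trimethylsilyl)oxy]octahydroazulen-8(1H)-one (not isolated) | C[Si](C)(C)O[C@H]1CC(C)(Cl)CC(=O)[C@@]2(C)CC[C@@](O[Si](C)(C)C)(C(C)C)[C@H]12 | intermediate
16 | (3R,3aS,4S,8aS)-3,4-dihydroxy-6,8a-dimethyl-3-(propan-2-yl)-2,3,3a,4,5,8a-hexahydroazulen-8(1H)-one | O[C@H]1CC(C)=CC(=O)[C@@]2(C)CC[C@@](O)(C(C)C)[C@H]12 | intermediate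
17 | angelic acid, (2Z)-2-methylbut-2-enoic acid | C/C=C(/C)C(=O)O | starting material
18 | (2Z)-2-methylbut-2-enoic 2,4,6-trichlorobenzoic anhydride (not isolated) | C/C=C(/C)C(=O)OC(=O)c1c(Cl)cc(Cl)cc1Cl | intermediate
19 | (3R,3aS,4S,8aS)-3-hydroxy-6,8a-dimethyl-8-oxo-3-(propan-2-yl)-1,2,3,3a,4,5,8,8a-octahydroazulen-4-yl (2Z)-2-methylbut-2-enoate | C/C=C(/C)C(=O)O[C@H]1CC(C)=CC(=O)[C@@]2(C)CC[C@@](O)(C(C)C)[C@H]12 | intermediate
20 | (3R,3aS,4S,8S,8aS)-3,8-dihydroxy-6,8a-dimethyl-3-(propan-2-yl)-1,2,3,3a,4,5,8,8a-octahydroazulen-4-yl (2Z)-2-methylbut-2-enoate (10α-alcohol) | C/C=C(/C)C(=O)O[C@H]1CC(C)=C[C@H](O)[C@@]2(C)CC[C@@](O)(C(C)C)[C@H]12 | intermediate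
21 | (3R,3aS,4S,8R,8aS)-3-hydroxy-6,8a-dimethyl-3-(propan-2-yl)-1,2,3,3a,4,5,8,8a-octahydroazulene-4,8-diyl bis[(2Z)-2-methylbut-2-enoate] | C/C=C(/C)C(=O)O[C@H]1CC(C)=C[C@@H](OC(=O)/C(C)=C\C)[C@@]2(C)CC[C@@](O)(C(C)C)[C@H]12 | target

Total step count: 14
Longest linear sequence: 14 steps (from 1; angelic acid 17 is purchased)

Steps most likely to fail, with fallbacks

1. Step 14 (together with the facial outcome of step 13). Displacement at a secondary allylic carbinol flanked by the quaternary C1 may be slow and may leak into SN2′ substitution at C8 or elimination to a diene. Separately, the hydride of step 13 could add from the α-face, in which case the alcohol would already be 10β. The fallback sets out from enone 19 and replaces inversion by reagent control. Corey–Bakshi–Shibata reduction with (S)-2-methyl-CBS-oxazaborolidine and catecholborane in toluene at −78 °C, with the quaternary C1 flank as the large group, should give (3R,3aS,4S,8R,8aS)-3,8-dihydroxy-6,8a-dimethyl-3-(propan-2-yl)-1,2,3,3a,4,5,8,8a-octahydroazulen-4-yl (2Z)-2-methylbut-2-enoate F1. This alcohol is then esterified with retention by the mixed anhydride 18 under the conditions of step 12, and the route is rejoined at 21. The same retentive esterification applies if step 13 itself delivers F1.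

2. Step 6. The facial selectivity of the hydroboration could erode because the β-isopropyl group on the allylic C4 competes with the α-methyl on C1, which would give the cis-fused 6α-alcohol. The fallback sets out from enone 6 and hydroborates before the isopropyl group is present. Excess BH3·THF reduces the enone carbonyl anti to the methyl and hydroborates the resulting allylic borinate in the same flask from the β-face. Oxidation (NaOH, H2O2) should give (1'S,3a'S,7'S,7a'R)-3a'-methyloctahydrospiro[[1,3]dioxolane-2,4'-indene]-1',7'-diol F2. Silylation of the less hindered equatorial C6 hydroxyl (TBSCl, imidazole, DMF) gives the mono-TBS ether F3. Dess–Martin oxidation gives (3a'S,7'S,7a'S)-7'-(tert-butyldimethylsilyloxy)-3a'-methylhexahydrospiro[[1,3]dioxolane-2,4'-inden]-1'(2'H)-one F4. Addition of i-PrMgCl/CeCl3 anti to the adjacent C5–C6 bond and the C1 methyl gives the tertiary alcohol F5, and TBAF returns the route to 9.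

3. Step 11. The oxidative opening may be accompanied by cleavage of the external cyclopropane bond, which would give a ring-retained α-alkylated ketone, or by Lewis-acid-induced loss of the tertiary C4 oxygen. The fallback sets out from ketone 12 and uses a 1,2-shift ring expansion instead. Silylation (TMSCl, imidazole) gives (1R,3aS,7S,7aS)-3a,5-dimethyl-1-(propan-2-yl)-1,7-bis[(trimethylsilyl)oxy]octahydro-4H-inden-4-one F6. Sc(OTf)3-catalysed homologation with trimethylsilyldiazomethane, in which the less substituted C8 migrates and a 1,3-silyl shift follows, gives the ring-expanded enol silane (3R,3aS,4S,8aS)-6,8a-dimethyl-3-(propan-2-yl)-3,4,8-tris[(trimethylsilyl)oxy]-1,2,3,3a,4,5,6,8a-octahydroazulene F7. Saegusa–Ito dehydrogenation (Pd(OAc)2, MeCN) and acidic work-up return the route to 16.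

Further compounds
F1 | step 14 | (3R,3aS,4S,8R,8aS)-3,8-dihydroxy-6,8a-dimethyl-3-(propan-2-yl)-1,2,3,3a,4,5,8,8a-octahydroazulen-4-yl (2Z)-2-methylbut-2-enoate | C/C=C(/C)C(=O)O[C@H]1CC(C)=C[C@@H](O)[C@@]2(C)CC[C@@](O)(C(C)C)[C@H]12
F2 | step 6 | (1'S,3a'S,7'S,7a'R)-3a'-methyloctahydrospiro[[1,3]dioxolane-2,4'-indene]-1',7'-diol | O[C@H]1CCC3(OCCO3)[C@@]2(C)CC[C@H](O)[C@H]12
F3 | step 6 | (1'S,3a'S,7'S,7a'R)-7'-(tert-butyldimethylsilyloxy)-3a'-methyloctahydrospiro[[1,3]dioxolane-2,4'-inden]-1'-ol | CC(C)(C)[Si](C)(C)O[C@H]1CCC3(OCCO3)[C@@]2(C)CC[C@H](O)[C@H]12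
F4 | step 6 | (3a'S,7'S,7a'S)-7'-(tert-butyldimethylsilyloxy)-3a'-methylhexahydrospiro[[1,3]dioxolane-2,4'-inden]-1'(2'H)-one | CC(C)(C)[Si](C)(C)O[C@H]1CCC3(OCCO3)[C@@]2(C)CCC(=O)[C@H]12
F5 | step 6 | (1'R,3a'S,7'S,7a'S)-7'-(tert-butyldimethylsilyloxy)-3a'-methyl-1'-(propan-2-yl)octahydrospiro[[1,3]dioxolane-2,4'-inden]-1'-ol | CC(C)(C)[Si](C)(C)O[C@H]1CCC3(OCCO3)[C@@]2(C)CC[C@@](O)(C(C)C)[C@H]12
F6 | step 11 | (1R,3aS,7S,7aS)-3a,5-dimethyl-1-(propan-2-yl)-1,7-bis[(trimethylsilyl)oxy]octahydro-4H-inden-4-one | C[Si](C)(C)O[C@H]1CC(C)C(=O)[C@@]2(C)CC[C@@](O[Si](C)(C)C)(C(C)C)[C@H]12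
F7 | step 11 | (3R,3aS,4S,8aS)-6,8a-dimethyl-3-(propan-2-yl)-3,4,8-tris[(trimethylsilyl)oxy]-1,2,3,3a,4,5,6,8a-octahydroazulene | C[Si](C)(C)O[C@H]1CC(C)C=C(O[Si](C)(C)C)[C@@]2(C)CC[C@@](O[Si](C)(C)C)(C(C)C)[C@H]12
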